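**Retrosynthetic overview**
- The target is a linear tridepside, ring C acid → ring B → ring A. The last step is hydrogenolysis of three benzyl groups; before it, the ester between rings C and B is made by acylating the O4 phenol of ring B with 2,4-bis(benzyloxy)-3,6-dimethylbenzoyl chloride.
- The strategy rests on ring A being a 2,4-dioxygenated benzoate: C1 carboxyl, O2 (methyl ether), C3 methyl, O4 carrying the ring B acyl group meta to O2, C5–H, C6 methyl. This is the resorcinol monoester pattern that a 3-acyloxy-1,4-enyne and CO deliver.
- Ring A is opened at its C1–C2 and C2–C3 bonds (C2 comes from CO), and the aryl ester bond at C4 is traced back to a propargylic ester on the future C5. This gives enyne ester 12, in which the methyl-bearing alkyne carbon is the future C3, the inner alkyne carbon the future C4 and the enoate alkene the future C6 and C1.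
- Ester 12 comes from benzyl 3-methylbut-2-enoate (SeO2), 1-propynylmagnesium bromide and ring B acid 10. Rings B and C both come from methyl 2,4-dihydroxy-3,6-dimethylbenzoate 5.
- Ring order: rings B and C are bought as arenes; ring A is the only ring built (step 9). Then O2 methylation, MOM removal, ring C acylation and hydrogenolysis follow.

Key step: step 9

Remark: the target has no stereocentre; alcohol 4 and ester 12 are used as racemates because their single carbinol centre becomes the aromatic C5–H of ring A in step 9.

**Route**

Step 1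
Reactants: 1 benzyl 3-methylbut-2-enoate
Product: 2 benzyl (E)-3-methyl-4-oxobut-2-enoate
Conditions: SeO2 (1.2 equiv), 1,4-dioxane, reflux
Reagents that add atoms: selenium dioxide, O=[Se]=O
Why: Riley allylic oxidation; the ene/[2,3]-sigmatropic sequence attacks the methyl group trans to the ester of the trisubstituted alkene, so the E-configured 4-oxo enoate should form as it does for the lower alkyl esters.

Step 2
Reactants: 2 benzyl (E)-3-methyl-4-oxobut-2-enoate; 3 1-propynylmagnesium bromide
Product: 4 benzyl (E)-4-hydroxy-3-methylhept-2-en-5-ynoate (racemic)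
Conditions: THF, −78 °C; then aq. NH4Cl
Reagents that add atoms: none
Why: Grignard 1,2-addition; at −78 °C the alkynylmagnesium reagent adds to the aldehyde much faster than to the ester or in conjugate fashion, the E-alkene prevents lactonisation, and the new carbinol centre is formed as a racemate that step 9 erases.

Step 3
Reactants: 5 methyl 2,4-dihydroxy-3,6-dimethylbenzoate
Product: 6 methyl 5-formyl-2,4-dihydroxy-3,6-dimethylbenzoate
Conditions: Cl2CHOMe, TiCl4, CH2Cl2, 0 °C; then H2O
Reagents that add atoms: dichloromethyl methyl ether, COC(Cl)Cl; water, O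
Why: Rieche formylation; C5 is the only free ring position, lies ortho to O4 and para to O2, and is reached by the chloro(methoxy)methyl cation under titanium phenoxide direction, with hydrolysis on work-up giving the aldehyde.

Step 4
Reactants: 6 methyl 5-formyl-2,4-dihydroxy-3,6-dimethylbenzoate
Product: 7 methyl 2,4-dihydroxy-3,5,6-trimethylbenzoate
Conditions: Et3SiH (3 equiv), TFA, CH2Cl2, rt
Reagents that add atoms: none
Why: Ionic hydrogenation; the protonated aldehyde, flanked by an ortho and a para hydroxyl, is reduced through the benzylic cation (quinone methide) to the methyl group by two hydride transfers, while the ester is inert.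

Step 5
Reactants: 7 methyl 2,4-dihydroxy-3,5,6-trimethylbenzoate
Product: 8 methyl 2-hydroxy-4-(methoxymethoxy)-3,5,6-trimethylbenzoate
Conditions: MOMCl (1.1 equiv), iPr2NEt, CH2Cl2, 0 °C → rt
Reagents that add atoms: chloromethyl methyl ether, COCCl
Why: Selective Williamson-type O-alkylation; the O2 hydroxyl is held in a hydrogen bond to the ester carbonyl, so the small electrophile should react at the free O4 hydroxyl despite its two flanking methyl groups.

Step 6
Reactants: 8 methyl 2-hydroxy-4-(methoxymethoxy)-3,5,6-trimethylbenzoate
Product: 9 methyl 2-methoxy-4-(methoxymethoxy)-3,5,6-trimethylbenzoate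
Conditions: MeI, K2CO3, DMF, 50 °C
Reagents that add atoms: iodomethane, CI
Why: Williamson methylation; with O4 blocked, carbonate in DMF opens the chelate and the O2 phenoxide is methylated by the unhindered iodomethane, the MOM acetal being base-stable.

Step 7
Reactants: 9 methyl 2-methoxy-4-(methoxymethoxy)-3,5,6-trimethylbenzoate
Product: 10 2-methoxy-4-(methoxymethoxy)-3,5,6-trimethylbenzoic acid
Conditions: KOH, DMSO/H2O, 100 °C; then cold aq. KHSO4 to pH 3–4
Reagents that add atoms: potassium hydroxide, [K+].[OH-]
Why: Saponification; poorly solvated hydroxide in hot aqueous DMSO should cleave the di-ortho-substituted methyl ester, the ethers and the MOM acetal are base-stable, and cold buffered acidification spares the MOM group.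

Step 8
Reactants: 10 2-methoxy-4-(methoxymethoxy)-3,5,6-trimethylbenzoic acid; 4 benzyl (E)-4-hydroxy-3-methylhept-2-en-5-ynoate (racemic)
Product: 12 benzyl (E)-3-methyl-4-[2-methoxy-4-(methoxymethoxy)-3,5,6-trimethylbenzoyloxy]hept-2-en-5-ynoate (racemic), via acid chloride 11 (not isolated)
Conditions: 1-chloro-N,N,2-trimethylprop-1-en-1-amine, CH2Cl2, 0 °C → rt; then 4, Et3N, DMAP, CH2Cl2, rt → 40 °C
Reagents that add atoms: none
Why: Esterification through the acid chloride; the chloroenamine forms the aroyl chloride under neutral conditions that spare the MOM acetal, and DMAP-catalysed acyl transfer to a secondary alcohol is far easier than esterifying a flanked phenol, with no new stereocentre formed.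

Step 9
Reactants: 12 benzyl (E)-3-methyl-4-[2-methoxy-4-(methoxymethoxy)-3,5,6-trimethylbenzoyloxy]hept-2-en-5-ynoate (racemic); 13 carbon monoxide
Product: 14 benzyl 2-hydroxy-3,6-dimethyl-4-[2-methoxy-4-(methoxymethoxy)-3,5,6-trimethylbenzoyloxy]benzoate
Conditions: [Rh(CO)2Cl]2 (5 mol %, monovalent rhodium), CO (5 atm), 1,2-dichloroethane, 80 °C
Reagents that add atoms: none
Why: Monovalent rhodium binds the alkyne of 12, the aroyl carbonyl oxygen adds to the inner alkyne carbon and the old carbinol C–O bond breaks, so the acyloxy group shifts 1,2 (the new aryl ester bond at C4 of ring A) and leaves a rhodium vinylcarbene at the methyl-bearing carbon (future C3 of ring A) in conjugation with the enoate alkene. The carbene and the dienyl unit close to a rhodacyclohexadiene of trivalent rhodium, CO inserts as C2 of ring A and reductive elimination forms the C1–C2 and C2–C3 bonds (equivalently, a dienylketene undergoes 6π electrocyclisation), so ring A closes in a [5+1] mode as a cyclohexa-2,4-dienone whose β-keto ester enolises at once to the phenol hydrogen-bonded to the benzyl ester. The closest known reaction type is the rhodium-catalysed carbonylative [5+1] benzannulation of 3-acyloxy-1,4-enynes with CO to resorcinol monoesters. No stereocentre is created and the carbinol centre of 12 becomes the aromatic C5–H of ring A, so the racemate suffices. The step needs the 1,2-shift to win over the 1,3-shift to an allenyl ester, which a methyl-capped alkyne tends to favour; this is countered by the reversibility of the 1,3-shift under rhodium, by the electron-rich aroyl carbonyl as migrating group and by the conjugated E-alkene, which turns its hydrogen inward and its ester outward and traps the carbene irreversibly under CO with aromatisation as driving force. The outcome places the ring B acyl group on O4 and leaves O2 free, so the later methylation needs no differentiation.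

Step 10
Reactants: 14 benzyl 2-hydroxy-3,6-dimethyl-4-[2-methoxy-4-(methoxymethoxy)-3,5,6-trimethylbenzoyloxy]benzoate
Product: 15 benzyl 2-methoxy-3,6-dimethyl-4-[2-methoxy-4-(methoxymethoxy)-3,5,6-trimethylbenzoyloxy]benzoate
Conditions: MeI, K2CO3, DMF, 40 °C
Reagents that add atoms: iodomethane, CI
Why: Williamson methylation; the O2 hydroxyl of ring A is the only acidic site, and carbonate with iodomethane should not cleave the di-ortho-substituted aryl ester or the benzyl ester.

Step 11
Reactants: 15 benzyl 2-methoxy-3,6-dimethyl-4-[2-methoxy-4-(methoxymethoxy)-3,5,6-trimethylbenzoyloxy]benzoate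
Product: 16 benzyl 4-(4-hydroxy-2-methoxy-3,5,6-trimethylbenzoyloxy)-2-methoxy-3,6-dimethylbenzoate
Conditions: HCl (dioxane solution), MeOH/CH2Cl2, rt
Reagents that add atoms: none
Why: Acid-catalysed acetal exchange; the MOM group leaves as dimethoxymethane, methanol traps the methoxymethyl cation before it can attack the free C5 position of ring A, and the hindered aryl and benzyl esters resist acid methanolysis at room temperature.

Step 12
Reactants: 5 methyl 2,4-dihydroxy-3,6-dimethylbenzoate
Product: 17 methyl 2,4-bis(benzyloxy)-3,6-dimethylbenzoate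
Conditions: BnBr (2.5 equiv), K2CO3, DMF, 70 °C
Reagents that add atoms: benzyl bromide, BrCc1ccccc1
Why: Williamson benzylation; excess benzyl bromide and carbonate in warm DMF alkylate both the free O4 hydroxyl and the chelated O2 hydroxyl.

Step 13
Reactants: 17 methyl 2,4-bis(benzyloxy)-3,6-dimethylbenzoate
Product: 18 2,4-bis(benzyloxy)-3,6-dimethylbenzoic acid
Conditions: KOH, DMSO/H2O, 100 °C; then aq. HCl
Reagents that add atoms: potassium hydroxide, [K+].[OH-]
Why: Saponification of a hindered methyl benzoate by hydroxide in hot aqueous DMSO, as in step 7; benzyl ethers are stable to base.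

Step 14
Reactants: 18 2,4-bis(benzyloxy)-3,6-dimethylbenzoic acid; 16 benzyl 4-(4-hydroxy-2-methoxy-3,5,6-trimethylbenzoyloxy)-2-methoxy-3,6-dimethylbenzoate
Product: 20 benzyl 4-{4-[2,4-bis(benzyloxy)-3,6-dimethylbenzoyloxy]-2-methoxy-3,5,6-trimethylbenzoyloxy}-2-methoxy-3,6-dimethylbenzoate, via acid chloride 19 (not isolated)
Conditions: (COCl)2, DMF (cat.), CH2Cl2, 0 °C → rt, evaporate; then 16, NaH (1.05 equiv), THF, 0 °C → rt
Reagents that add atoms: none
Why: Acylation of a phenoxide by an acid chloride; the sodium phenoxide of 16 should be nucleophilic enough to overcome the double ortho-substitution on both partners, the ortho-alkoxy aroyl chloride ionises readily towards an acylium-like transition state, and one equivalent of NaH leaves the two existing esters untouched.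

Step 15
Reactants: 20 benzyl 4-{4-[2,4-bis(benzyloxy)-3,6-dimethylbenzoyloxy]-2-methoxy-3,5,6-trimethylbenzoyloxy}-2-methoxy-3,6-dimethylbenzoate
Product: 21 4-{4-[2,4-dihydroxy-3,6-dimethylbenzoyloxy]-2-methoxy-3,5,6-trimethylbenzoyloxy}-2-methoxy-3,6-dimethylbenzoic acid (CNP0425440.0)
Conditions: H2 (1 atm), 10% Pd/C, EtOAc/THF, rt
Reagents that add atoms: none
Why: Catalytic hydrogenolysis; the two benzyl ethers and the benzyl ester are cleaved at their benzylic C–O bonds, whereas aryl esters, methyl ethers and the arenes are inert, giving the target, which has no stereocentre.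

**Compound list**
1 | benzyl 3-methylbut-2-enoate | CC(C)=CC(=O)OCc1ccccc1 | starting material
2 | benzyl (E)-3-methyl-4-oxobut-2-enoate | O=C/C(C)=C/C(=O)OCc1ccccc1 | intermediate
3 | 1-propynylmagnesium bromide | CC#C[Mg]Br | starting material
4 | benzyl (E)-4-hydroxy-3-methylhept-2-en-5-ynoate (racemic) | CC#CC(O)/C(C)=C/C(=O)OCc1ccccc1 | intermediate
5 | methyl 2,4-dihydroxy-3,6-dimethylbenzoate | COC(=O)c1c(C)cc(O)c(C)c1O | starting material
6 | methyl 5-formyl-2,4-dihydroxy-3,6-dimethylbenzoate | COC(=O)c1c(C)c(C=O)c(O)c(C)c1O | intermediate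
7 | methyl 2,4-dihydroxy-3,5,6-trimethylbenzoate | COC(=O)c1c(C)c(C)c(O)c(C)c1O | intermediate
8 | methyl 2-hydroxy-4-(methoxymethoxy)-3,5,6-trimethylbenzoate | COC(=O)c1c(C)c(C)c(OCOC)c(C)c1O | intermediate
9 | methyl 2-methoxy-4-(methoxymethoxy)-3,5,6-trimethylbenzoate | COC(=O)c1c(C)c(C)c(OCOC)c(C)c1OC | intermediate
10 | 2-methoxy-4-(methoxymethoxy)-3,5,6-trimethylbenzoic acid | OC(=O)c1c(C)c(C)c(OCOC)c(C)c1OC | intermediate
11 | 2-methoxy-4-(methoxymethoxy)-3,5,6-trimethylbenzoyl chloride (not isolated) | ClC(=O)c1c(C)c(C)c(OCOC)c(C)c1OC | intermediate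
12 | benzyl (E)-3-methyl-4-[2-methoxy-4-(methoxymethoxy)-3,5,6-trimethylbenzoyloxy]hept-2-en-5-ynoate (racemic) | CC#CC(OC(=O)c1c(C)c(C)c(OCOC)c(C)c1OC)/C(C)=C/C(=O)OCc1ccccc1 | intermediate
13 | carbon monoxide | [C-]#[O+] | starting material
14 | benzyl 2-hydroxy-3,6-dimethyl-4-[2-methoxy-4-(methoxymethoxy)-3,5,6-trimethylbenzoyloxy]benzoate | COCOc1c(C)c(C)c(C(=O)Oc2cc(C)c(C(=O)OCc3ccccc3)c(O)c2C)c(OC)c1C | intermediate
15 | benzyl 2-methoxy-3,6-dimethyl-4-[2-methoxy-4-(methoxymethoxy)-3,5,6-trimethylbenzoyloxy]benzoate | COCOc1c(C)c(C)c(C(=O)Oc2cc(C)c(C(=O)OCc3ccccc3)c(OC)c2C)c(OC)c1C | intermediate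
16 | benzyl 4-(4-hydroxy-2-methoxy-3,5,6-trimethylbenzoyloxy)-2-methoxy-3,6-dimethylbenzoate | COc1c(C)c(O)c(C)c(C)c1C(=O)Oc1cc(C)c(C(=O)OCc2ccccc2)c(OC)c1C | intermediate
17 | methyl 2,4-bis(benzyloxy)-3,6-dimethylbenzoate | COC(=O)c1c(C)cc(OCc2ccccc2)c(C)c1OCc1ccccc1 | intermediate
18 | 2,4-bis(benzyloxy)-3,6-dimethylbenzoic acid | OC(=O)c1c(C)cc(OCc2ccccc2)c(C)c1OCc1ccccc1 | intermediate
19 | 2,4-bis(benzyloxy)-3,6-dimethylbenzoyl chloride (not isolated) | ClC(=O)c1c(C)cc(OCc2ccccc2)c(C)c1OCc1ccccc1 | intermediate
20 | benzyl 4-{4-[2,4-bis(benzyloxy)-3,6-dimethylbenzoyloxy]-2-methoxy-3,5,6-trimethylbenzoyloxy}-2-methoxy-3,6-dimethylbenzoate | COc1c(C)c(OC(=O)c2c(C)c(C)c(OC(=O)c3c(C)cc(OCc4ccccc4)c(C)c3OCc5ccccc5)c(C)c2OC)cc(C)c1C(=O)OCc6ccccc6 | intermediate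
21 | 4-{4-[2,4-dihydroxy-3,6-dimethylbenzoyloxy]-2-methoxy-3,5,6-trimethylbenzoyloxy}-2-methoxy-3,6-dimethylbenzoic acid (CNP0425440.0) | COc1c(C)c(OC(=O)c2c(C)c(C)c(OC(=O)c3c(C)cc(O)c(C)c3O)c(C)c2OC)cc(C)c1C(=O)O | target

**Step count**
Total steps: 15. Longest linear sequence: 11 (steps 3, 4, 5, 6, 7, 8, 9, 10, 11, 14, 15).

**Steps most likely to fail**

1. Step 9. The methyl-capped alkyne may divert the acyloxy group into a 1,3-shift, giving an allenyl ester that is carbonylated in a [4+1] sense or decomposes. The electron-poor enoate terminus may also capture the carbene too slowly. Fallback, by classical depside chemistry: starting from 5, the methyl ester would be hydrolysed (KOH, H2O/DMSO, 60 °C, cold acidification to avoid decarboxylation) to 2,4-dihydroxy-3,6-dimethylbenzoic acid F1. The carboxylate would be benzylated selectively (BnBr, KHCO3, DMF, rt) to benzyl 2,4-dihydroxy-3,6-dimethylbenzoate F2. The non-chelated, more acidic O4 hydroxyl of F2 would then be acylated (K2CO3, acetone, or NaH, THF) with acid chloride 11, prepared from 10 as in step 8. This sequence comes back to the route at 14.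

2. Step 14. Acyl transfer between a di-ortho-substituted aroyl chloride and a phenoxide flanked by two methyl groups may be too slow, so that the acid chloride is lost to hydrolysis or the phenoxide attacks an existing ester. Fallback: starting from 18 and 16, acid-mediated condensation with trifluoroacetic anhydride in toluene at rt. The acid is converted into 2,4-bis(benzyloxy)-3,6-dimethylbenzoic trifluoroacetic anhydride F3, which ionises to a linear, unhindered acylium ion that the free phenol captures. This returns to the route at 20.

3. Step 8. Acylation of the doubly activated secondary alcohol by the hindered aroyl chloride may be sluggish, allowing base-induced isomerisation at the acidic γ-position of 4. Fallback: starting from 10 and 4, Mitsunobu esterification (PPh3, DIAD, THF, 0 °C → rt). The carboxylate then attacks the activated carbinol carbon, so steric demand at the acyl carbon no longer matters, and inversion is irrelevant for the racemate. This returns to the route at 12.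

**Further compounds**
F1 | step 9 | 2,4-dihydroxy-3,6-dimethylbenzoic acid | Cc1cc(O)c(C)c(O)c1C(=O)O
F2 | step 9 | benzyl 2,4-dihydroxy-3,6-dimethylbenzoate | Cc1cc(O)c(C)c(O)c1C(=O)OCc1ccccc1
F3 | step 14 | 2,4-bis(benzyloxy)-3,6-dimethylbenzoic trifluoroacetic anhydride | Cc1cc(OCc2ccccc2)c(C)c(OCc2ccccc2)c1C(=O)OC(=O)C(F)(F)F
F0 | step 8 | none | none
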